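**Conventions.** "Farnesyl" means the (2E,6E)-3,7,11-trimethyldodeca-2,6,10-trien-1-yl group. Flavanone locants (O1, C2, C3, C4, C4a, C5–C8, C8a; rings A, B, C) are used for the corresponding atoms at every stage. MOM = methoxymethyl, TIPS = triisopropylsilyl. Compounds 1–25 belong to the route; 25 is the target.

## The problem

Target 25 is (2S)-6-farnesyl-5,7,3',5'-tetrahydroxyflavanone. A phloroglucinol-type ring A is fused through C4a–C8a to the pyranone ring C, and C2 carries the 3,5-dihydroxyphenyl ring B. C2 is the only stereocentre, so nothing in the molecule can relay configuration to it and it must come from a reagent or catalyst. Flavanones open reversibly to 2'-hydroxychalcones under base, so C2 should be set by a stereospecific event and kept away from base afterwards. The regiochemical core of the problem is that C4a is flanked by two oxygens: C5–O lies next to the farnesyl group on C6, and C8a–O lies para to it. Which of them becomes O1 decides between the 6-farnesyl and the 8-farnesyl flavanone, and a free acylphloroglucinol cannot tell them apart. The farnesyl chain has three trisubstituted alkenes and a benzylic–allylic methylene between two oxygens. This excludes hydrogenolysis, quinone oxidants and electrophilic halogen, and it makes strong acid dangerous because the flanking phenols can cyclise onto the chain. The enabling feature is that O1 (on C8a) and the C4 carbonyl carbon (on C4a) are neighbouring substituents of ring A, with the C5 oxygen on the other side of C4a. A C4a–C8a aryne flanked by a C5 alkoxy group can therefore accept both atoms from one carboxylate, oxygen at C8a and acyl at C4a, and the oxygen delivered in this way is the only free phenol of ring A.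

## Retrosynthesis

**25 from 24.** The four aryl O–CH2OMe bonds are cut last. MOM ethers are preferred to benzyl ethers (hydrogenolysis would reduce the chain), to silyl ethers (they would not survive the fluoride of the key step) and to methyl ethers (their removal needs boron halides). They also direct the two lithiations that build ring A. The forward step must be a mild acetal cleavage that spares the chain and C2.

**24 from 23.** O1–C2 is cut. The neighbouring option, oxa-Michael closure of a chalcone, would create C2 without control. An SN2 closure shifts the stereochemical problem to a secondary benzylic carbinol of opposite configuration, (3R) in 23, which a ketone reduction can supply. The ring B oxygens are meta to this carbon and do not stabilise a benzylic cation, so inversion without ionisation is a reasonable demand. Precursor 23 is acyclic and has the C8a phenol as its only free phenol.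

**23 from 22.** The carbinol O–Si bond is cut. The hydroxyl has to be masked during the aryne step, because an alkoxide would add to the aryne and a free OH would quench the aryl anion. The mask must come off without touching the acetals, which points to a bulky silyl ether (TIPS in 22).

**22 from 13 and 19.** C8a–O1 and C4a–C4 are cut together, leading to aryne 21 (released from silyl triflate 13) and the carboxylate 20 of acid 19. A Friedel–Crafts or ortho-lithiation acylation would form only C4a–C4 and leave the two ortho oxygens to be told apart by protecting-group manoeuvres. Here the oxygen arrives with the acyl group and is automatically the free one. The cut splits the molecule into an achiral arene fragment and a three-carbon acid that carries ring B and the stereocentre. The forward reaction must add oxygen at C8a and acyl at C4a, and must tolerate the silyl ether, the acetals and the alkenes.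

**13 from 11, 8 and 7.** The C4a–Si and C8a–OTf bonds lead back through the silylated carbamate 11 and the carbamate 8 to phenol 7. Phenol 7 is symmetric, so its two ortho positions are identical and each is activated by the carbamate and by an OMOM group. The directed silylation therefore has no regiochemical choice to make.

**7 from 6, and 6 from 3 and 4; 3 from 2 and 1.** The C6–farnesyl bond is cut to the aryllithium 5 of silyl ether 3 and farnesyl bromide 4. Lithiation between two OMOM groups is the most reliable way to place an allylic chain there without acid, and it leaves the alkene geometry alone. The silyl ether on the third oxygen does not direct and is later exchanged for the carbamate. The cost is the statistical bis-protection of phloroglucinol 1 to 2.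

**19 from 18, 17, 16, 15 and 14.** The stereocentre is traced to the β-keto ester 16 by asymmetric transfer hydrogenation (17), followed by silylation (18) and saponification (19). Keto ester 16 comes from acetophenone 15 by C-acylation, and 15 from commercial 3',5'-dihydroxyacetophenone 14. A catalytic ketone reduction is preferred to an auxiliary-based acetate aldol, which would add steps and stoichiometric chiral material.

## Roads not taken

**Alternative 1:** C2–C3 is cut. A diazomethyl ketone A1, with the diazo carbon as C3 and ring B attached as a benzyl ether on the C8a oxygen, would be decomposed by a chiral dirhodium tetracarboxylate Rh2(O2CR*)4. The carbenoid would insert into the benzylic C–H bond, closing ring C and setting C2 in one step to give the silyl-protected flavanone A2.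
- Merits: ring B enters as an achiral benzyl unit, so the five-step chiral acid branch disappears. The all-silyl protection could be removed with buffered fluoride, so no acid would come near the farnesyl chain. In both respects this road is better than the chosen one.
- Weak points: the carbenoid is of the acceptor-only type, the least selective class. Its classical competitor in exactly this arrangement is attack on the ether oxygen to form a five-membered oxonium ylide, followed by a [1,2]-benzyl shift. Three nucleophilic trisubstituted alkenes in the same molecule invite cyclopropanation. A1 also needs a benzoic acid whose two ortho oxygens are already differentiated, so the 6- versus 8-farnesyl question is moved into the substrate synthesis and not answered by the key step.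
- Comparison: the chosen plan is longer, but it takes its configuration from a ketone transfer hydrogenation and an SN2 inversion, and its regiochemistry from the key step itself.

**Alternative 2:** ring A itself is cut (C8–C8a, C6–C7, C4a–C8a). Heating the 2-farnesyl-3-silyloxycyclobutenone A3 with the siloxyalkyne A4 would trigger ring opening, [2+2] addition, a second opening and six-electron closure to give phenol A5.
- Merits: the farnesyl group is locked between two silyloxy groups and the C8a oxygen is the only free phenol, with no statistical protection. This is better than step 1 of the chosen route, which depends on separating a statistical mixture.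
- Weak points: it solves only the ring A problem, which the chosen route solves in four steps from phloroglucinol. A3 and A4 each need several steps. Ketene intermediates would be generated thermally beside three alkenes. C4a–C4, ring C and C2 would still be unaddressed, and the silyl ethers of A5 would not survive fluoride-triggered aryne chemistry.
- Comparison: the chosen plan relies on a cheap starting material and standard lithiation chemistry, and its key step addresses the flavanone and not only the arene.

**Alternative 3:** C3–C4 and O1–C2 are cut. Salicylaldehyde A6 would condense with trimethyl orthoformate A8 under a chiral Brønsted acid to a 4-methoxy ortho-quinone methide, which would add styrene A7 in a [4+2] sense to give the 4-methoxyflavan A9 as C4 epimers.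
- Merits: it is the most convergent option. Both ring C bonds and C2 form at once, the ring B piece is trivial, and if it worked it would be clearly shorter than the chosen route.
- Weak points: the cycloaddition wants an electron-rich alkene, but the oxygens of A7 are meta to the vinyl group and do not raise its nucleophilicity by resonance. Face selectivity would rest on ion pairing with a cationic heterodiene and an unactivated styrene. The acid would operate beside five acid-labile acetals and a farnesyl chain whose alkenes are better nucleophiles than A7. A9 is at the wrong oxidation level, so hydrolysis and oxidation at C4 add two steps. A6 needs the same differentiated phenol as the chosen route plus a formylation.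
- Comparison: the chosen plan is longer, but each of its selectivities has a structural cause that can be named.

Key step: step 13

Assumption: the sense of induction in step 10 is taken from the aryl ketone model of TsDPEN transfer hydrogenation, in which the (R,R)-ligand gives the (R)-carbinol when the aryl group outranks the second ketone substituent.

## Route

Step 1
Reactants: 1 phloroglucinol
Product: 2 3,5-bis(methoxymethoxy)phenol
Conditions: MOMCl (2.0 equiv), i-Pr2NEt, CH2Cl2/DMF, 0 °C → rt
Reagents that add atoms: chloromethyl methyl ether, COCCl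
Why: Statistical O-alkylation (Williamson-type acetal formation) of a symmetric triol; the bis-ether should be separable by chromatography from the mono- and tris-ethers, and the mono-ether can be recycled.

Step 2
Reactants: 2 3,5-bis(methoxymethoxy)phenol
Product: 3 [3,5-bis(methoxymethoxy)phenoxy]triisopropylsilane
Conditions: TIPSCl, imidazole, DMF, rt
Reagents that add atoms: chlorotriisopropylsilane, CC(C)[Si](Cl)(C(C)C)C(C)C
Why: Standard phenol silylation; the bulky silyl ether does not direct metalation and shields its two flanking positions in step 3.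

Step 3
Reactants: 3 [3,5-bis(methoxymethoxy)phenoxy]triisopropylsilane; 4 (2E,6E)-farnesyl bromide
Product: 6 [4-farnesyl-3,5-bis(methoxymethoxy)phenoxy]triisopropylsilane, via aryllithium 5 (not isolated)
Conditions: n-BuLi, THF, 0 °C; then 4, −78 °C → rt
Reagents that add atoms: none
Why: Directed ortho-metalation at the one position chelated by both acetal groups, then SN2 alkylation at the primary allylic carbon of 4, which should leave the 2E,6E geometry untouched.

Step 4
Reactants: 6 [4-farnesyl-3,5-bis(methoxymethoxy)phenoxy]triisopropylsilane
Product: 7 4-farnesyl-3,5-bis(methoxymethoxy)phenol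
Conditions: TBAF, THF, 0 °C; aq. NH4Cl
Reagents that add atoms: none
Why: Fluoride cleavage of an aryl silyl ether; acetals and alkenes are inert, and the oxygen para to the farnesyl group is now the only free one.

Step 5
Reactants: 7 4-farnesyl-3,5-bis(methoxymethoxy)phenol
Product: 8 4-farnesyl-3,5-bis(methoxymethoxy)phenyl N-isopropylcarbamate
Conditions: i-PrNCO, Et3N (cat.), CH2Cl2, rt
Reagents that add atoms: isopropyl isocyanate, CC(C)N=C=O
Why: Base-catalysed addition of a phenol to an isocyanate; the secondary carbamate serves as a directing group that can later be removed under mild amine base.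

Step 6
Reactants: 8 4-farnesyl-3,5-bis(methoxymethoxy)phenyl N-isopropylcarbamate
Product: 11 4-farnesyl-3,5-bis(methoxymethoxy)-2-(trimethylsilyl)phenyl N-isopropylcarbamate, via N-silyl carbamate 9 (not isolated), via aryllithium 10 (not isolated)
Conditions: TBSOTf, TMEDA, Et2O, 0 °C → rt; n-BuLi, TMEDA, −78 °C; TMSCl, −78 °C → rt; 10% aq. citric acid
Reagents that add atoms: chlorotrimethylsilane, C[Si](C)(C)Cl
Why: In situ N-silylation makes the carbamate tertiary so that it directs ortho-lithiation (directed ortho-metalation) instead of fragmenting; the two ortho positions of symmetric 8 are identical and each is activated by carbamate and OMOM, −78 °C should suppress the anionic Fries shift, and the N–Si bond is hydrolysed on work-up.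

Step 7
Reactants: 11 4-farnesyl-3,5-bis(methoxymethoxy)-2-(trimethylsilyl)phenyl N-isopropylcarbamate
Product: 13 4-farnesyl-3,5-bis(methoxymethoxy)-2-(trimethylsilyl)phenyl trifluoromethanesulfonate, via phenol 12 (not isolated)
Conditions: Et2NH, DBU, MeCN, 40 °C; then PhNTf2, rt
Reagents that add atoms: N-phenylbis(trifluoromethanesulfonimide), O=S(=O)(N(c1ccccc1)S(=O)(=O)C(F)(F)F)C(F)(F)F
Why: Base-induced elimination of isopropyl isocyanate from the deprotonated carbamate (trapped by diethylamine as a urea) frees the hindered phenoxide, which is sulfonylated in the same flask; the mild triflyl-transfer reagent should spare the acetals and the aryl–silicon bond.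

Step 8
Reactants: 14 3',5'-dihydroxyacetophenone
Product: 15 3',5'-bis(methoxymethoxy)acetophenone
Conditions: MOMCl, i-Pr2NEt, CH2Cl2, 0 °C → rt
Reagents that add atoms: chloromethyl methyl ether, COCCl
Why: Exhaustive O-alkylation of both phenols (Williamson-type acetal formation).

Step 9
Reactants: 15 3',5'-bis(methoxymethoxy)acetophenone
Product: 16 methyl 3-[3,5-bis(methoxymethoxy)phenyl]-3-oxopropanoate
Conditions: NaH, (MeO)2CO, THF, reflux; then AcOH
Reagents that add atoms: dimethyl carbonate, COC(=O)OC
Why: Claisen-type C-acylation of the ketone enolate with a carbonate ester, driven by deprotonation of the β-keto ester product; the acetals are base-stable.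

Step 10
Reactants: 16 methyl 3-[3,5-bis(methoxymethoxy)phenyl]-3-oxopropanoate
Product: 17 methyl (3R)-3-[3,5-bis(methoxymethoxy)phenyl]-3-hydroxypropanoate
Conditions: RuCl[(R,R)-TsDPEN](p-cymene) (1 mol %), HCO2H/Et3N (5:2), 30 °C
Reagents that add atoms: none
Why: Noyori asymmetric transfer hydrogenation of an aryl ketone; the metal-hydride/N–H pair delivers hydrogen to the face fixed by the CH/π contact between the substrate aryl group and the cymene ligand, which with the (R,R)-ligand should give the (3R)-carbinol, and the buffered medium does not touch the acetals.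

Step 11
Reactants: 17 methyl (3R)-3-[3,5-bis(methoxymethoxy)phenyl]-3-hydroxypropanoate
Product: 18 methyl (3R)-3-[3,5-bis(methoxymethoxy)phenyl]-3-(triisopropylsilyloxy)propanoate
Conditions: TIPSOTf, 2,6-lutidine, CH2Cl2, −78 → 0 °C
Reagents that add atoms: triisopropylsilyl trifluoromethanesulfonate, CC(C)[Si](OS(=O)(=O)C(F)(F)F)(C(C)C)C(C)C
Why: Silylation of a secondary alcohol with a silyl triflate and a hindered base; the configuration is not touched, and TIPS is the silyl group most resistant to base and fluoride.

Step 12
Reactants: 18 methyl (3R)-3-[3,5-bis(methoxymethoxy)phenyl]-3-(triisopropylsilyloxy)propanoate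
Product: 19 (3R)-3-[3,5-bis(methoxymethoxy)phenyl]-3-(triisopropylsilyloxy)propanoic acid
Conditions: LiOH, THF/MeOH/H2O, 0 °C → rt; then 1 M HCl to pH 4, 0 °C
Reagents that add atoms: lithium hydroxide, [Li+].[OH-]
Why: Saponification of a methyl ester; once the carboxylate has formed, β-elimination of the silyloxy group is disfavoured, and brief cold acidification to pH 4 should spare acetals and silyl ether.

Step 13
Reactants: 13 4-farnesyl-3,5-bis(methoxymethoxy)-2-(trimethylsilyl)phenyl trifluoromethanesulfonate; 19 (3R)-3-[3,5-bis(methoxymethoxy)phenyl]-3-(triisopropylsilyloxy)propanoic acid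
Product: 22 (3R)-1-[3-farnesyl-6-hydroxy-2,4-bis(methoxymethoxy)phenyl]-3-[3,5-bis(methoxymethoxy)phenyl]-3-(triisopropylsilyloxy)propan-1-one, via cesium carboxylate 20 (not isolated), via aryne 21 (not isolated)
Conditions: 19 (1.3 equiv), Cs2CO3 (0.65 equiv), MeOH, rt, then evaporation and drying (PhMe azeotrope); 13 (1.0 equiv), CsF (3 equiv), THF, sealed tube, 125 °C; aq. NH4Cl
Reagents that add atoms: none
Why: Fluoride attacks the trimethylsilyl group of 13 and triflate leaves, releasing aryne 21 slowly because CsF is sparingly soluble in THF. The carboxylate oxygen of 20 adds at C8a, the aryne carbon remote from the C5 methoxymethoxy group, so that the aryl anion develops at C4a where the adjacent C5–O bond stabilises it inductively, as with other 3-alkoxybenzynes. This anion attacks the carbonyl of the aryl ester just formed through a four-membered transition state, and the tetrahedral alkoxide opens to the ortho-acyl phenoxide, so C8a–O1 and C4a–C4 form in one operation. The closest known reaction type is the fluoride-induced insertion of arynes into the C–O bond of carboxylic acids, which gives ortho-hydroxyaryl ketones under these conditions. No ring is closed (the four-membered alkoxide is only a transient) and no stereocentre is formed; C3 of the acid is a spectator and keeps its (R) configuration. The step needs regioselectivity (oxygen at C8a, acyl at C4a), which the C5 alkoxy group beside the triple bond secures, and chemoselectivity for the carboxylate over the farnesyl alkenes (ene reaction) and over the product phenoxide, which the excess of pre-formed cesium salt and the slow release of 21 should secure. Because the salt is pre-formed and dried, no proton donor is present, so the aryl anion should acylate instead of being quenched to the simple aryl ester, and 22 stays as its cesium phenoxide, whose conjugation with the ketone should disfavour enolisation and loss of the silyloxy group.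

Step 14
Reactants: 22 (3R)-1-[3-farnesyl-6-hydroxy-2,4-bis(methoxymethoxy)phenyl]-3-[3,5-bis(methoxymethoxy)phenyl]-3-(triisopropylsilyloxy)propan-1-one
Product: 23 (3R)-1-[3-farnesyl-6-hydroxy-2,4-bis(methoxymethoxy)phenyl]-3-hydroxy-3-[3,5-bis(methoxymethoxy)phenyl]propan-1-one
Conditions: TBAF/AcOH (1:1), THF, rt
Reagents that add atoms: none
Why: Fluoride cleavage of the silyl ether; buffering with acetic acid should keep the β-hydroxy ketone from retro-aldol cleavage and elimination, and the acetals are unaffected.

Step 15
Reactants: 23 (3R)-1-[3-farnesyl-6-hydroxy-2,4-bis(methoxymethoxy)phenyl]-3-hydroxy-3-[3,5-bis(methoxymethoxy)phenyl]propan-1-one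
Product: 24 (2S)-6-farnesyl-5,7-bis(methoxymethoxy)-2-[3,5-bis(methoxymethoxy)phenyl]chroman-4-one
Conditions: PPh3, DIAD, THF, 0 °C → rt
Reagents that add atoms: none
Why: Intramolecular Mitsunobu etherification; the C8a phenol, the only free one, displaces the activated carbinol oxygen in a six-membered SN2 closure with inversion, turning (3R) into (2S), and the meta-oxygenated ring B gives little support to ionisation.

Step 16
Reactants: 24 (2S)-6-farnesyl-5,7-bis(methoxymethoxy)-2-[3,5-bis(methoxymethoxy)phenyl]chroman-4-one
Product: 25 (2S)-6-farnesyl-5,7-dihydroxy-2-(3,5-dihydroxyphenyl)chroman-4-one (CNP0186816.1)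
Conditions: 3 M aq. HCl/MeOH, rt → 40 °C
Reagents that add atoms: none
Why: Acid-catalysed acetal exchange with methanol removes the four MOM groups; dilute methanolic HCl is the established way to unmask MOM-protected prenylated flavonoids and should leave the side-chain alkenes and C2 intact if temperature and time are kept low.

## Compound list

1 | phloroglucinol (benzene-1,3,5-triol) | Oc1cc(O)cc(O)c1 | starting material
2 | 3,5-bis(methoxymethoxy)phenol | COCOc1cc(O)cc(OCOC)c1 | intermediate
3 | [3,5-bis(methoxymethoxy)phenoxy]triisopropylsilane | COCOc1cc(O[Si](C(C)C)(C(C)C)C(C)C)cc(OCOC)c1 | intermediate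
4 | (2E,6E)-farnesyl bromide | CC(C)=CCC/C(C)=C/CC/C(C)=C/CBr | starting material
5 | [2,6-bis(methoxymethoxy)-4-(triisopropylsilyloxy)phenyl]lithium (formed in situ) | [Li]c1c(OCOC)cc(O[Si](C(C)C)(C(C)C)C(C)C)cc1OCOC | intermediate
6 | [4-farnesyl-3,5-bis(methoxymethoxy)phenoxy]triisopropylsilane | CC(C)=CCC/C(C)=C/CC/C(C)=C/Cc1c(OCOC)cc(O[Si](C(C)C)(C(C)C)C(C)C)cc1OCOC | intermediate
7 | 4-farnesyl-3,5-bis(methoxymethoxy)phenol | CC(C)=CCC/C(C)=C/CC/C(C)=C/Cc1c(OCOC)cc(O)cc1OCOC | intermediate
8 | 4-farnesyl-3,5-bis(methoxymethoxy)phenyl N-isopropylcarbamate | CC(C)=CCC/C(C)=C/CC/C(C)=C/Cc1c(OCOC)cc(OC(=O)NC(C)C)cc1OCOC | intermediate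
9 | 4-farnesyl-3,5-bis(methoxymethoxy)phenyl N-(tert-butyldimethylsilyl)-N-isopropylcarbamate (formed in situ) | CC(C)=CCC/C(C)=C/CC/C(C)=C/Cc1c(OCOC)cc(OC(=O)N(C(C)C)[Si](C)(C)C(C)(C)C)cc1OCOC | intermediate
10 | 2-lithio derivative of 9 (formed in situ) | CC(C)=CCC/C(C)=C/CC/C(C)=C/Cc1c(OCOC)cc(OC(=O)N(C(C)C)[Si](C)(C)C(C)(C)C)c([Li])c1OCOC | intermediate
11 | 4-farnesyl-3,5-bis(methoxymethoxy)-2-(trimethylsilyl)phenyl N-isopropylcarbamate | CC(C)=CCC/C(C)=C/CC/C(C)=C/Cc1c(OCOC)cc(OC(=O)NC(C)C)c([Si](C)(C)C)c1OCOC | intermediate
12 | 4-farnesyl-3,5-bis(methoxymethoxy)-2-(trimethylsilyl)phenol (formed in situ) | CC(C)=CCC/C(C)=C/CC/C(C)=C/Cc1c(OCOC)cc(O)c([Si](C)(C)C)c1OCOC | intermediate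
13 | 4-farnesyl-3,5-bis(methoxymethoxy)-2-(trimethylsilyl)phenyl trifluoromethanesulfonate | CC(C)=CCC/C(C)=C/CC/C(C)=C/Cc1c(OCOC)cc(OS(=O)(=O)C(F)(F)F)c([Si](C)(C)C)c1OCOC | intermediate
14 | 3',5'-dihydroxyacetophenone | CC(=O)c1cc(O)cc(O)c1 | starting material
15 | 3',5'-bis(methoxymethoxy)acetophenone | CC(=O)c1cc(OCOC)cc(OCOC)c1 | intermediate
16 | methyl 3-[3,5-bis(methoxymethoxy)phenyl]-3-oxopropanoate | COC(=O)CC(=O)c1cc(OCOC)cc(OCOC)c1 | intermediate
17 | methyl (3R)-3-[3,5-bis(methoxymethoxy)phenyl]-3-hydroxypropanoate | COC(=O)C[C@H](c1cc(OCOC)cc(OCOC)c1)O | intermediate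
18 | methyl (3R)-3-[3,5-bis(methoxymethoxy)phenyl]-3-(triisopropylsilyloxy)propanoate | COC(=O)C[C@H](c1cc(OCOC)cc(OCOC)c1)O[Si](C(C)C)(C(C)C)C(C)C | intermediate
19 | (3R)-3-[3,5-bis(methoxymethoxy)phenyl]-3-(triisopropylsilyloxy)propanoic acid | OC(=O)C[C@H](c1cc(OCOC)cc(OCOC)c1)O[Si](C(C)C)(C(C)C)C(C)C | intermediate
20 | cesium (3R)-3-[3,5-bis(methoxymethoxy)phenyl]-3-(triisopropylsilyloxy)propanoate (formed in situ) | [Cs+].[O-]C(=O)C[C@H](c1cc(OCOC)cc(OCOC)c1)O[Si](C(C)C)(C(C)C)C(C)C | intermediate
21 | 4-farnesyl-3,5-bis(methoxymethoxy)benzyne (1,2-didehydrobenzene, formed in situ) | CC(C)=CCC/C(C)=C/CC/C(C)=C/CC1=C(OCOC)C#CC=C1OCOC | intermediate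
22 | (3R)-1-[3-farnesyl-6-hydroxy-2,4-bis(methoxymethoxy)phenyl]-3-[3,5-bis(methoxymethoxy)phenyl]-3-(triisopropylsilyloxy)propan-1-one | CC(C)=CCC/C(C)=C/CC/C(C)=C/Cc1c(OCOC)cc(O)c(c1OCOC)C(=O)C[C@H](c1cc(OCOC)cc(OCOC)c1)O[Si](C(C)C)(C(C)C)C(C)C | intermediate
23 | (3R)-1-[3-farnesyl-6-hydroxy-2,4-bis(methoxymethoxy)phenyl]-3-hydroxy-3-[3,5-bis(methoxymethoxy)phenyl]propan-1-one | CC(C)=CCC/C(C)=C/CC/C(C)=C/Cc1c(OCOC)cc(O)c(c1OCOC)C(=O)C[C@H](c1cc(OCOC)cc(OCOC)c1)O | intermediate
24 | (2S)-6-farnesyl-5,7-bis(methoxymethoxy)-2-[3,5-bis(methoxymethoxy)phenyl]chroman-4-one | CC(C)=CCC/C(C)=C/CC/C(C)=C/Cc1c(OCOC)cc2c(c1OCOC)C(=O)C[C@@H](c1cc(OCOC)cc(OCOC)c1)O2 | intermediate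
25 | (2S)-6-farnesyl-5,7-dihydroxy-2-(3,5-dihydroxyphenyl)chroman-4-one (CNP0186816.1) | CC(C)=CCC/C(C)=C/CC/C(C)=C/Cc1c(O)cc2c(c1O)C(=O)C[C@@H](c1cc(O)cc(O)c1)O2 | target

## Step count and least certain steps

Total step count: 16. Longest linear sequence: 11 steps (steps 1–7 and 13–16, from 1); the acid branch (steps 8–12) has 5 steps.

**Step 13 (key step).**
- What may go wrong: the C4a aryl anion may be quenched by adventitious proton sources before it transfers the acyl group, which would stop the reaction at simple O-arylation. At 125 °C the silyloxy group may slowly be lost by β-elimination or by fluoride attack at silicon, which would erode the stereocentre through chalcone formation. The aryne may also be consumed by ene reaction with farnesyl alkenes or by arylation of the product phenoxide.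
- Fallback (sets out from 8 and 19, returns at 22): the two bonds would be made by directed ortho-metalation instead of an aryne. Acid 19 would be coupled with N,O-dimethylhydroxylamine hydrochloride (EDC, i-Pr2NEt) to the Weinreb amide (3R)-3-[3,5-bis(methoxymethoxy)phenyl]-N-methoxy-N-methyl-3-(triisopropylsilyloxy)propanamide F1. Carbamate 8 would be N-silylated and lithiated as in step 6 (9, then 10), and 10 would be acylated with F1 at −78 °C to give, after citric acid work-up, the ortho-acyl carbamate 2-{(3R)-3-[3,5-bis(methoxymethoxy)phenyl]-3-(triisopropylsilyloxy)propanoyl}-4-farnesyl-3,5-bis(methoxymethoxy)phenyl N-isopropylcarbamate F2. The carbamate, now on an ortho-acyl phenol, would be cleaved with diethylamine in MeCN at rt to give 22.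

**Step 6.**
- What may go wrong: an acetal may be cleaved by the silyl triflate before N-silylation is complete. A carbamate anion that is not silylated may fragment to isocyanate and phenoxide. Lateral lithiation at the benzylic–allylic methylene of the farnesyl group may compete.
- Fallback (sets out from 7, returns at 12): a tertiary carbamate that needs no silyl triflate. Phenol 7 would be carbamoylated (Et2NCOCl, NaH, THF) to 4-farnesyl-3,5-bis(methoxymethoxy)phenyl N,N-diethylcarbamate F3. Lithiation with s-BuLi/TMEDA in THF at −78 °C and quenching with TMSCl would give 4-farnesyl-3,5-bis(methoxymethoxy)-2-(trimethylsilyl)phenyl N,N-diethylcarbamate F4. LiAlH4 in THF would reduce the carbamate away to phenol 12, which would then be isolated and triflated (PhNTf2, Cs2CO3) to 13.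

**Step 15.**
- What may go wrong: the activated β-hydroxy ketone may eliminate to the 2'-hydroxychalcone, which recloses without stereocontrol and erodes enantiomeric purity. The phenol is hindered and hydrogen-bonded to the ketone, so displacement may be slow.
- Fallback (sets out from 23, returns at 24): resolution in place of stereospecific closure. Diol 23 would be dehydrated on purpose (MsCl, Et3N) to the chalcone (E)-1-[3-farnesyl-6-hydroxy-2,4-bis(methoxymethoxy)phenyl]-3-[3,5-bis(methoxymethoxy)phenyl]prop-2-en-1-one F5. This closes by oxa-Michael addition (NaOAc, EtOH, reflux) to racemic 6-farnesyl-5,7-bis(methoxymethoxy)-2-[3,5-bis(methoxymethoxy)phenyl]chroman-4-one F6. Kinetic resolution by asymmetric transfer hydrogenation (RhCl(C5Me5)[TsDPEN] of the hand that reduces the (2R)-ketone faster, HCO2H/Et3N) would convert the (2R)-enantiomer into the cis-alcohol (2R,4R)-6-farnesyl-5,7-bis(methoxymethoxy)-2-[3,5-bis(methoxymethoxy)phenyl]chroman-4-ol F7 and leave (2S)-configured 24. The same resolution could upgrade partly eroded 24 from the Mitsunobu reaction.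

**Step 16.**
- What may go wrong: protonation of the 2',3'-alkene of the farnesyl chain may lead to cyclisation of the freed C5 or C7 phenol onto it (chroman formation) or to cation–olefin cyclisation further along the chain. The non-chelated acetals may be removed incompletely under conditions mild enough to avoid this.
- Fallback (sets out from 24, returns at 25): Lewis-acid-mediated exchange of acetal for silyl ether instead of protic hydrolysis. TMSOTf with 2,2'-bipyridyl in CH2Cl2 at 0 °C would transfer each methoxymethyl group to a bipyridyl nitrogen and leave the aryl oxygens silylated, giving (2S)-6-farnesyl-5,7-bis(trimethylsilyloxy)-2-[3,5-bis(trimethylsilyloxy)phenyl]chroman-4-one F8. Water at neutral pH on work-up would hydrolyse the aryl silyl ethers to 25, so no free Brønsted acid meets the farnesyl chain.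

## Further compounds

F1 | step 13 | (3R)-3-[3,5-bis(methoxymethoxy)phenyl]-N-methoxy-N-methyl-3-(triisopropylsilyloxy)propanamide | CON(C)C(=O)C[C@H](c1cc(OCOC)cc(OCOC)c1)O[Si](C(C)C)(C(C)C)C(C)C
F2 | step 13 | 2-{(3R)-3-[3,5-bis(methoxymethoxy)phenyl]-3-(triisopropylsilyloxy)propanoyl}-4-farnesyl-3,5-bis(methoxymethoxy)phenyl N-isopropylcarbamate | CC(C)=CCC/C(C)=C/CC/C(C)=C/Cc1c(OCOC)cc(OC(=O)NC(C)C)c(c1OCOC)C(=O)C[C@H](c1cc(OCOC)cc(OCOC)c1)O[Si](C(C)C)(C(C)C)C(C)C
F3 | step 6 | 4-farnesyl-3,5-bis(methoxymethoxy)phenyl N,N-diethylcarbamate | CC(C)=CCC/C(C)=C/CC/C(C)=C/Cc1c(OCOC)cc(OC(=O)N(CC)CC)cc1OCOC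
F4 | step 6 | 4-farnesyl-3,5-bis(methoxymethoxy)-2-(trimethylsilyl)phenyl N,N-diethylcarbamate | CC(C)=CCC/C(C)=C/CC/C(C)=C/Cc1c(OCOC)cc(OC(=O)N(CC)CC)c([Si](C)(C)C)c1OCOC
F5 | step 15 | (E)-1-[3-farnesyl-6-hydroxy-2,4-bis(methoxymethoxy)phenyl]-3-[3,5-bis(methoxymethoxy)phenyl]prop-2-en-1-one | CC(C)=CCC/C(C)=C/CC/C(C)=C/Cc1c(OCOC)cc(O)c(c1OCOC)C(=O)/C=C/c1cc(OCOC)cc(OCOC)c1
F6 | step 15 | racemic 6-farnesyl-5,7-bis(methoxymethoxy)-2-[3,5-bis(methoxymethoxy)phenyl]chroman-4-one | CC(C)=CCC/C(C)=C/CC/C(C)=C/Cc1c(OCOC)cc2c(c1OCOC)C(=O)CC(c1cc(OCOC)cc(OCOC)c1)O2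
F7 | step 15 | (2R,4R)-6-farnesyl-5,7-bis(methoxymethoxy)-2-[3,5-bis(methoxymethoxy)phenyl]chroman-4-ol | CC(C)=CCC/C(C)=C/CC/C(C)=C/Cc1c(OCOC)cc2c(c1OCOC)[C@H](O)C[C@H](c1cc(OCOC)cc(OCOC)c1)O2
F8 | step 16 | (2S)-6-farnesyl-5,7-bis(trimethylsilyloxy)-2-[3,5-bis(trimethylsilyloxy)phenyl]chroman-4-one | CC(C)=CCC/C(C)=C/CC/C(C)=C/Cc1c(O[Si](C)(C)C)cc2c(c1O[Si](C)(C)C)C(=O)C[C@@H](c1cc(O[Si](C)(C)C)cc(O[Si](C)(C)C)c1)O2
A1 | alternative 1 | 2-diazo-1-{2-[3,5-bis(tert-butyldimethylsilyloxy)benzyloxy]-4,6-bis(tert-butyldimethylsilyloxy)-5-farnesylphenyl}ethanone | CC(C)=CCC/C(C)=C/CC/C(C)=C/Cc1c(O[Si](C)(C)C(C)(C)C)cc(OCc2cc(O[Si](C)(C)C(C)(C)C)cc(O[Si](C)(C)C(C)(C)C)c2)c(C(=O)C=[N+]=[N-])c1O[Si](C)(C)C(C)(C)C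
A2 | alternative 1 | (2S)-6-farnesyl-5,7-bis(tert-butyldimethylsilyloxy)-2-[3,5-bis(tert-butyldimethylsilyloxy)phenyl]chroman-4-one | CC(C)=CCC/C(C)=C/CC/C(C)=C/Cc1c(O[Si](C)(C)C(C)(C)C)cc2c(c1O[Si](C)(C)C(C)(C)C)C(=O)C[C@@H](c1cc(O[Si](C)(C)C(C)(C)C)cc(O[Si](C)(C)C(C)(C)C)c1)O2
A3 | alternative 2 | 2-farnesyl-3-(triisopropylsilyloxy)cyclobut-2-en-1-one | CC(C)=CCC/C(C)=C/CC/C(C)=C/CC1=C(O[Si](C(C)C)(C(C)C)C(C)C)CC1=O
A4 | alternative 2 | (triisopropylsilyloxy)acetylene | C#CO[Si](C(C)C)(C(C)C)C(C)C
A5 | alternative 2 | 4-farnesyl-3,5-bis(triisopropylsilyloxy)phenol | CC(C)=CCC/C(C)=C/CC/C(C)=C/Cc1c(O[Si](C(C)C)(C(C)C)C(C)C)cc(O)cc1O[Si](C(C)C)(C(C)C)C(C)C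
A6 | alternative 3 | 3-farnesyl-6-hydroxy-2,4-bis(methoxymethoxy)benzaldehyde | CC(C)=CCC/C(C)=C/CC/C(C)=C/Cc1c(OCOC)cc(O)c(C=O)c1OCOC
A7 | alternative 3 | 3,5-bis(methoxymethoxy)styrene | C=Cc1cc(OCOC)cc(OCOC)c1
A8 | alternative 3 | trimethyl orthoformate | COC(OC)OC
A9 | alternative 3 | (2S)-6-farnesyl-4-methoxy-5,7-bis(methoxymethoxy)-2-[3,5-bis(methoxymethoxy)phenyl]chromane, C4 epimers | CC(C)=CCC/C(C)=C/CC/C(C)=C/Cc1c(OCOC)cc2c(c1OCOC)C(OC)C[C@@H](c1cc(OCOC)cc(OCOC)c1)O2
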